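**Strategy.** The route rests on cutting the quinone ring (ring A) at its C2=C3 double bond, the only ring bond flanked on both sides by carbonyl carbons (C1, C4) that sit on the arene (C4a, C8a). Both arms are therefore hung on one benzene ring as allylic carbinols by carbonyl additions: a vinyl carbinol (C4, C3) and a 2-methylene-1,3-diol arm (C1, C2 and the side chain) carrying the (R)-carbinol, set by asymmetric allylation. Ring-closing metathesis joins C2 to C3 with loss of ethylene, and MnO2 in the same flask turns the 1,4-dihydronaphthalene-1,4-diol into the 1,4-naphthoquinone. Esterification and removal of two MOM ethers finish the synthesis.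

Key step: step 7

Remark: the side-chain carbinol keeps the descriptor (R) in every intermediate, because the carbon that becomes C2 always outranks the side-chain CH2.

**Step 1**
Reactants: 1 acrolein
Product: 3 2-bromoacrolein, via 2,3-dibromopropanal 2 (not isolated)
Conditions: Br2, CH2Cl2, −78 °C; then Et3N, −78 °C to rt; distilled and used fresh
Reagents that add atoms: bromine, BrBr
Why: Bromination–dehydrobromination: bromine adds across the enal C=C and Et3N then removes the acidic α-proton with loss of the β-bromide (E1cB), which leaves the α-bromo enal.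

**Step 2**
Reactants: 3 2-bromoacrolein
Product: 4 (R)-2-bromohexa-1,5-dien-3-ol
Conditions: allylSnBu3, Ti(OiPr)4 (10 mol %), (R)-BINOL (20 mol %), 4 Å MS, CH2Cl2, −20 °C; aq NaHCO3
Reagents that add atoms: allyltributylstannane, C=CC[Sn](CCCC)(CCCC)CCCC
Why: Keck asymmetric allylation: the (R)-BINOL–titanium Lewis acid should direct allyl transfer from tin to the Re face of the aldehyde, which sets the (R)-carbinol (the bromovinyl group outranks the allyl CH2), the only stereocentre of the target.

**Step 3**
Reactants: 4 (R)-2-bromohexa-1,5-dien-3-ol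
Product: 5 (R)-2-bromo-6-methylhepta-1,5-dien-3-ol
Conditions: second-generation Grubbs catalyst (3 mol %), 2-methyl-2-butene (large excess), CH2Cl2, rt to 40 °C
Reagents that add atoms: 2-methyl-2-butene, CC=C(C)C
Why: Olefin cross-metathesis with an excess of 2-methyl-2-butene exchanges the terminal methylene for an isopropylidene group, while the hindered, electron-poor 2-bromo-1-alkene and the carbinol centre stay untouched.

**Step 4**
Reactants: 6 2,5-dihydroxybenzaldehyde
Product: 7 2,5-bis(methoxymethoxy)benzaldehyde
Conditions: MOMCl, i-Pr2NEt, CH2Cl2, 0 °C to rt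
Reagents that add atoms: chloromethyl methyl ether (MOMCl), COCCl
Why: O-Alkylation of both phenols (MOM ether formation) gives acetals that survive organolithium reagents, direct the later ortho-lithiation and can be removed by dilute acid at the end.

**Step 5**
Reactants: 7 2,5-bis(methoxymethoxy)benzaldehyde; 1 acrolein
Product: 9 lactol 3-ethenyl-4,7-bis(methoxymethoxy)-1,3-dihydro-2-benzofuran-1-ol, via hydroxy aldehyde 8 (not isolated)
Conditions: LiN(Me)CH2CH2NMe2 (from the diamine and n-BuLi), THF, −20 °C; n-BuLi, −20 °C; acrolein, −78 °C; H2O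
Reagents that add atoms: none
Why: Directed ortho-metalation of an α-amino alkoxide formed in the flask: the lithium amide masks the aldehyde, n-BuLi removes the only proton ortho to this group (also ortho to a MOM ether), the aryllithium adds 1,2 to acrolein, and hydrolysis frees the aldehyde, which closes on the new carbinol to the lactol (a diastereomer mixture of no consequence).

**Step 6**
Reactants: 9 lactol 3-ethenyl-4,7-bis(methoxymethoxy)-1,3-dihydro-2-benzofuran-1-ol; 5 (R)-2-bromo-6-methylhepta-1,5-dien-3-ol
Product: 11 triol (3R)-1-[2-(1-hydroxyprop-2-en-1-yl)-3,6-bis(methoxymethoxy)phenyl]-6-methyl-2-methylidenehept-5-ene-1,3-diol, via dilithio alkoxide 10 (not isolated)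
Conditions: 5, t-BuLi (3 equiv), Et2O, −78 to 0 °C; then sodium salt of 9 (NaH, THF, 0 °C), −78 to 0 °C; H2O
Reagents that add atoms: none
Why: Bromine–lithium exchange on the lithium alkoxide gives a 2-lithioallyl alkoxide that cannot eliminate (oxide is no leaving group) and adds 1,2 to the aldehyde tautomer released from the lactolate; the new carbinol centre forms without control and is erased later, and the (R) centre is not involved.

**Step 7**
Reactants: 11 triol (3R)-1-[2-(1-hydroxyprop-2-en-1-yl)-3,6-bis(methoxymethoxy)phenyl]-6-methyl-2-methylidenehept-5-ene-1,3-diol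
Product: 13 2-[(1R)-1-hydroxy-4-methylpent-3-en-1-yl]-5,8-bis(methoxymethoxy)naphthalene-1,4-dione, via dihydronaphthalenetriol 12 (not isolated)
Conditions: second-generation Grubbs catalyst (5–10 mol %), 1,4-benzoquinone (10 mol %), CH2Cl2 (0.005 M), 40 °C; then activated MnO2 (excess), rt
Reagents that add atoms: none
Why: Ring-closing olefin metathesis followed in the same flask by MnO2 oxidation: the Ru alkylidene loads on the monosubstituted vinyl carbinol olefin (C3), adds across the 1,1-disubstituted olefin of the other arm (C2) to a ruthenacyclobutane and cycloreverts with loss of ethylene, closing the six-membered ring through the new C2=C3 bond. The closest known reaction type is ring-closing metathesis of bis(allylic alcohols) to trisubstituted cyclohexenes, in which free allylic hydroxyls are tolerated and often accelerating. The closure is a six-membered carbocyclisation onto the benzene ring and keeps no new stereocentre, since the two ring carbinol centres (diastereomer mixtures in 11 and 12) are erased by the oxidation and the (R) side-chain centre is not touched. The step needs chemoselectivity among three olefins: the trisubstituted prenyl olefin is the least reactive and could only close four- or nine-membered rings, and 1,4-benzoquinone suppresses Ru–H migration of the allylic carbinols. MnO2 then has to oxidise only one doubly activated (benzylic and allylic) ring carbinol as an alcohol, because the resulting 4-hydroxynaphthalen-1(4H)-one tautomerises to the naphthalene-1,4-diol, which MnO2 oxidises at once to the quinone. The side-chain carbinol is only allylic and hindered, and once the quinone has formed it is deactivated, which should secure its survival.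

**Step 8**
Reactants: 13 2-[(1R)-1-hydroxy-4-methylpent-3-en-1-yl]-5,8-bis(methoxymethoxy)naphthalene-1,4-dione
Product: 14 (1R)-1-[5,8-bis(methoxymethoxy)-1,4-dioxo-1,4-dihydronaphthalen-2-yl]-4-methylpent-3-en-1-yl butanoate
Conditions: (n-PrCO)2O, pyridine, DMAP (cat.), CH2Cl2, 0 °C to rt
Reagents that add atoms: butanoic anhydride, CCCC(=O)OC(=O)CCC
Why: DMAP-catalysed acylation of the only free hydroxyl proceeds with retention at the carbinol centre.

**Step 9**
Reactants: 14 (1R)-1-[5,8-bis(methoxymethoxy)-1,4-dioxo-1,4-dihydronaphthalen-2-yl]-4-methylpent-3-en-1-yl butanoate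
Product: 15 butylshikonin, (1R)-1-(5,8-dihydroxy-1,4-dioxo-1,4-dihydronaphthalen-2-yl)-4-methylpent-3-en-1-yl butanoate
Conditions: 2 M aq HCl, THF, rt, argon, dark
Reagents that add atoms: none
Why: Acid-catalysed hydrolysis of the two aryl MOM acetals, eased by the peri carbonyl groups, should release the chelated naphthazarin hydroxyls while the secondary butanoate and the trisubstituted olefin survive dilute acid at room temperature.

**Compound list**

1 | acrolein (prop-2-enal) | C=CC=O | starting material
2 | 2,3-dibromopropanal (racemic) | O=CC(Br)CBr | intermediate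
3 | 2-bromoacrolein (2-bromoprop-2-enal) | C=C(Br)C=O | intermediate
4 | (R)-2-bromohexa-1,5-dien-3-ol | O[C@H](CC=C)C(Br)=C | intermediate
5 | (R)-2-bromo-6-methylhepta-1,5-dien-3-ol | O[C@H](CC=C(C)C)C(Br)=C | intermediate
6 | 2,5-dihydroxybenzaldehyde | O=Cc1cc(O)ccc1O | starting material
7 | 2,5-bis(methoxymethoxy)benzaldehyde | O=Cc1cc(OCOC)ccc1OCOC | intermediate
8 | 2-(1-hydroxyprop-2-en-1-yl)-3,6-bis(methoxymethoxy)benzaldehyde (racemic, open form of 9) | O=Cc1c(C(O)C=C)c(OCOC)ccc1OCOC | intermediate
9 | 3-ethenyl-4,7-bis(methoxymethoxy)-1,3-dihydro-2-benzofuran-1-ol (lactol, diastereomer mixture, racemic) | OC1OC(C=C)c2c(OCOC)ccc(OCOC)c12 | intermediate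
10 | dilithio alkoxide: lithium (3R)-2-lithio-6-methylhepta-1,5-dien-3-olate | [Li]C(=C)[C@H](O[Li])CC=C(C)C | intermediate
11 | (3R)-1-[2-(1-hydroxyprop-2-en-1-yl)-3,6-bis(methoxymethoxy)phenyl]-6-methyl-2-methylidenehept-5-ene-1,3-diol (mixture at the two benzylic carbinols) | C=CC(O)c1c(OCOC)ccc(OCOC)c1C(O)C(=C)[C@H](O)CC=C(C)C | intermediate
12 | 2-[(1R)-1-hydroxy-4-methylpent-3-en-1-yl]-5,8-bis(methoxymethoxy)-1,4-dihydronaphthalene-1,4-diol (mixture at C1 and C4) | O[C@H](CC=C(C)C)C1=CC(O)c2c(OCOC)ccc(OCOC)c2C1O | intermediate
13 | 2-[(1R)-1-hydroxy-4-methylpent-3-en-1-yl]-5,8-bis(methoxymethoxy)naphthalene-1,4-dione | O[C@H](CC=C(C)C)C1=CC(=O)c2c(OCOC)ccc(OCOC)c2C1=O | intermediate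
14 | (1R)-1-[5,8-bis(methoxymethoxy)-1,4-dioxo-1,4-dihydronaphthalen-2-yl]-4-methylpent-3-en-1-yl butanoate | CCCC(=O)O[C@H](CC=C(C)C)C1=CC(=O)c2c(OCOC)ccc(OCOC)c2C1=O | intermediate
15 | butylshikonin, (1R)-1-(5,8-dihydroxy-1,4-dioxo-1,4-dihydronaphthalen-2-yl)-4-methylpent-3-en-1-yl butanoate | CCCC(=O)O[C@H](CC=C(C)C)C1=CC(=O)c2c(O)ccc(O)c2C1=O | target

**Step count.** Total: 9 steps. Longest linear sequence: 7 steps (steps 1, 2, 3, 6, 7, 8, 9).

**Steps most likely to fail**

Step 7. The side-chain carbinol may be oxidised in competition with the ring carbinols, or the intermediate diol may aromatise by loss of water before it is oxidised. In the fallback the side-chain oxygen is masked and ring closure and oxidation are run apart. It sets out from 5. Silylation (TBSCl, imidazole, DMF) gives the silyl ether F1. Bromine–lithium exchange (t-BuLi, Et2O, −78 °C) gives the vinyllithium F2, which is added to the sodium salt of 9 to give the diol F3. Ring-closing metathesis (second-generation Grubbs catalyst, CH2Cl2, 40 °C) gives the isolated dihydronaphthalenediol F4. Dess–Martin periodinane with NaHCO3 oxidises both ring carbinols, with no selectivity demand, to the silylated quinone F5. HF·pyridine in THF removes the silyl group, and the route is rejoined at 13.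

Step 6. The lactolate may open too slowly to its aldehyde form, or proton transfer to the basic vinyllithium may quench it. The fallback replaces the masked aldehyde by a lactone and sets out from 9. Oxidation of the lactol (PhI(OAc)2, TEMPO cat., CH2Cl2) gives the phthalide F6. Addition of 10 at −78 °C to the lactone carbonyl gives the hydroxy enone F7, in equilibrium with its cyclic hemiketal. 1,2-Reduction under Luche conditions (NaBH4, CeCl3·7H2O, MeOH, −40 °C) returns the route to triol 11.

Step 5. Lithiation may occur at a position ortho to only one MOM ether, or the excess base may polymerise acrolein. The fallback reverses the roles of the two arms and sets out from 7. Vinylmagnesium bromide (THF, −78 °C) turns the existing aldehyde into the vinyl carbinol arm, the allylic alcohol F8. n-BuLi (2.2 equiv) with TMEDA deprotonates the hydroxyl and then the ring position flanked by the alkoxide and a MOM ether, giving the dilithio species F9. DMF and aqueous work-up introduce the formyl group as hydroxy aldehyde 8, which closes to lactol 9, where the route is rejoined.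

**Further compounds**

F1 | step 7 | tert-butyl{[(3R)-2-bromo-6-methylhepta-1,5-dien-3-yl]oxy}dimethylsilane | CC(C)(C)[Si](C)(C)O[C@H](CC=C(C)C)C(Br)=C
F2 | step 7 | tert-butyl{[(3R)-2-lithio-6-methylhepta-1,5-dien-3-yl]oxy}dimethylsilane | [Li]C(=C)[C@H](O[Si](C)(C)C(C)(C)C)CC=C(C)C
F3 | step 7 | (3R)-3-[(tert-butyldimethylsilyl)oxy]-1-[2-(1-hydroxyprop-2-en-1-yl)-3,6-bis(methoxymethoxy)phenyl]-6-methyl-2-methylidenehept-5-en-1-ol | C=CC(O)c1c(OCOC)ccc(OCOC)c1C(O)C(=C)[C@H](O[Si](C)(C)C(C)(C)C)CC=C(C)C
F4 | step 7 | 2-[(1R)-1-[(tert-butyldimethylsilyl)oxy]-4-methylpent-3-en-1-yl]-5,8-bis(methoxymethoxy)-1,4-dihydronaphthalene-1,4-diol | CC(C)(C)[Si](C)(C)O[C@H](CC=C(C)C)C1=CC(O)c2c(OCOC)ccc(OCOC)c2C1O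
F5 | step 7 | 2-[(1R)-1-[(tert-butyldimethylsilyl)oxy]-4-methylpent-3-en-1-yl]-5,8-bis(methoxymethoxy)naphthalene-1,4-dione | CC(C)(C)[Si](C)(C)O[C@H](CC=C(C)C)C1=CC(=O)c2c(OCOC)ccc(OCOC)c2C1=O
F6 | step 6 | 3-ethenyl-4,7-bis(methoxymethoxy)-2-benzofuran-1(3H)-one | O=C1OC(C=C)c2c(OCOC)ccc(OCOC)c12
F7 | step 6 | (3R)-3-hydroxy-1-[2-(1-hydroxyprop-2-en-1-yl)-3,6-bis(methoxymethoxy)phenyl]-6-methyl-2-methylidenehept-5-en-1-one | C=CC(O)c1c(OCOC)ccc(OCOC)c1C(=O)C(=C)[C@H](O)CC=C(C)C
F8 | step 5 | 1-[2,5-bis(methoxymethoxy)phenyl]prop-2-en-1-ol | C=CC(O)c1cc(OCOC)ccc1OCOC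
F9 | step 5 | lithium 1-[2-lithio-3,6-bis(methoxymethoxy)phenyl]prop-2-en-1-olate | [Li]c1c(C(O[Li])C=C)c(OCOC)ccc1OCOC
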